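**Retrosynthetic overview**
1. Pongaflavanol comes from its C4 ketone, the (2S)-chromene-4,7-dione, by substrate-controlled 1,2-reduction. This sets C4 cis to the C2 phenyl group.
2. The ketone comes from an open-chain alkynyl acylketene acetal and (S)-4-phenyloxetan-2-one. The two alkyne carbons (future C4a and C8a) are inserted into the acyl C4–O1 bond of the four-membered lactone, which grows into the six-membered pyranone (ring C). The enol ether formed in this way then closes ring A onto C5 in the same flask.
3. Enabling feature: in ring C, O1–C2–C3–C4 is a beta-oxy-acyl (aldol) array, that is a beta-lactone, and C4a=C8a lies between an acyl carbon and an oxygen like a hydrated ynone. In ring A, C5(OMe)=C6–C7=O is an acylketene acetal less methanol, and C8 is quaternary, so nothing can enolise or aromatise there.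
4. Ring order: oxetanone (from the chiral-pool hydroxy acid), then ring C, then ring A. The open chain comes from methyl acetoacetate by double prenylation, ketone-to-alkyne conversion and acylation of 1,1-dimethoxyethene.

Key step: step 6

Remark: core atoms are named by flavan numbering (O1, C2, C3, C4, C4a, C5 to C8, C8a). Ring C is the pyran ring and ring A is the carbocycle.

**Step 1**
Reactants: 1 methyl acetoacetate; 2 prenyl bromide (1-bromo-3-methylbut-2-ene)
Product: 3 methyl 2-acetyl-5-methyl-2-(3-methylbut-2-en-1-yl)hex-4-enoate
Conditions: 2 (2.3 equiv), K2CO3 (3 equiv), DMF, 23 to 50 °C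
Reagents that add atoms: none
Why: Double SN2 C-alkylation of the stabilised enolate with a reactive allylic bromide (acetoacetic ester alkylation) should build the quaternary carbon that becomes C8 with both prenyl groups in place.

**Step 2**
Reactants: 3 methyl 2-acetyl-5-methyl-2-(3-methylbut-2-en-1-yl)hex-4-enoate
Product: 5 methyl 2-ethynyl-5-methyl-2-(3-methylbut-2-en-1-yl)hex-4-enoate, via enol phosphate 4 (not isolated)
Conditions: LiN(iPr)2 (1.1 equiv), THF, −78 °C; ClP(O)(OEt)2, −78 to 23 °C; LiN(iPr)2 (2.3 equiv), −78 to 23 °C; aq NH4Cl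
Reagents that add atoms: none
Why: The acetyl CH3 is the only enolisable position, so O-phosphorylation followed by base-induced elimination of diethyl phosphate (methyl ketone to terminal alkyne by enol phosphate elimination) should give the alkyne, and the quaternary neighbour rules out isomerisation to an allene.

**Step 3**
Reactants: 5 methyl 2-ethynyl-5-methyl-2-(3-methylbut-2-en-1-yl)hex-4-enoate
Product: 6 2-ethynyl-5-methyl-2-(3-methylbut-2-en-1-yl)hex-4-enoic acid
Conditions: KOH, MeOH/H2O, 65 °C; then cold dilute HCl to pH 3
Reagents that add atoms: potassium hydroxide [K+].[OH-]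
Why: Saponification of the hindered ester should proceed on heating, because neither the alkyne (no propargylic hydrogen) nor the prenyl groups are sensitive to base.

**Step 4**
Reactants: 6 2-ethynyl-5-methyl-2-(3-methylbut-2-en-1-yl)hex-4-enoic acid; 7 1,1-dimethoxyethene
Product: 9 4-ethynyl-1,1-dimethoxy-7-methyl-4-(3-methylbut-2-en-1-yl)octa-1,6-dien-3-one, via acid chloride 8 (not isolated)
Conditions: 1-chloro-N,N,2-trimethylprop-1-en-1-amine (1.1 equiv), CH2Cl2, 0 °C; then 7 (2 equiv), Et3N (1.5 equiv), 0 to 40 °C
Reagents that add atoms: none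
Why: C-acylation of a ketene acetal by an acid chloride, with loss of HCl to Et3N, is the known route to acylketene acetals; the neutral chloroenamine makes the acid chloride without free HCl that would add to the prenyl groups, and 8 has no alpha hydrogen, so it cannot form a ketene.

**Step 5**
Reactants: 10 (S)-3-hydroxy-3-phenylpropanoic acid
Product: 12 (S)-4-phenyloxetan-2-one, via mixed sulfonic anhydride 11 (not isolated)
Conditions: PhSO2Cl (2 equiv), pyridine, 0 °C
Reagents that add atoms: none
Why: Beta-lactonisation by carboxyl activation closes the ring through attack of the hydroxyl group on the activated acyl carbon, so the C–O bond at the stereocentre is never broken and the (S) configuration of the future C2 is retained.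

**Step 6**
Reactants: 9 4-ethynyl-1,1-dimethoxy-7-methyl-4-(3-methylbut-2-en-1-yl)octa-1,6-dien-3-one; 12 (S)-4-phenyloxetan-2-one
Product: 16 (2S)-5-methoxy-8,8-bis(3-methylbut-2-en-1-yl)-2-phenyl-2,3-dihydro-4H-chromene-4,7(8H)-dione, via lithium acetylide 13 (not isolated), via hydroxy ynone 14 (not isolated), via dihydropyranone 15 (not isolated)
Conditions: LiN(iPr)2 (1.0 equiv), THF, −78 °C; 12 (1.05 equiv), −78 °C; then camphor-10-sulfonic acid (2.5 equiv), CH2Cl2, 4 Å MS, −78 to 23 °C
Reagents that add atoms: none
Why: Proposed new method: the hard lithium acetylide 13 should attack the strained acyl carbon of 12 with acyl–oxygen cleavage, as lithium acetylides do with five- and six-membered lactones and lithium ester enolates do with oxetan-2-ones, and the cold acid quench should give the aldol-type hydroxy ynone 14 before retro-aldol or elimination can start. Acid then drives the 6-endo-dig oxa-Michael closure of O1 onto C8a (closest known type: beta-hydroxy ynone to 2,3-dihydro-4H-pyran-4-one), so that the two alkyne carbons stand inserted between C4 and O1 and the four-membered lactone has become the six-membered pyranone 15. Only at this point is C4a an enol-ether carbon, and it closes ring A by a 6-(enolendo)-exo-trig attack on the protonated acylketene acetal carbon C5, helped by the gem-dialkyl effect of C8. Loss of methanol and of the C4a proton leaves C5(OMe)=C6 and restores C4a=C8a, which places the methoxy group at C5 without any regiochemically ambiguous O-methylation. No stereocentre is made in this step: C2 is carried over from 12 because no bond to it is broken at any stage. The step needs acyl over alkyl C–O cleavage and addition over enolisation (hard nucleophile, −78 °C, no Lewis acid), 6-endo over 5-exo closure (polarisation of the ynone), and the right order of events (the alkyne is inert toward C5 until O1 has added).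

**Step 7**
Reactants: 16 (2S)-5-methoxy-8,8-bis(3-methylbut-2-en-1-yl)-2-phenyl-2,3-dihydro-4H-chromene-4,7(8H)-dione
Product: 17 pongaflavanol = (2S,4S)-4-hydroxy-5-methoxy-8,8-bis(3-methylbut-2-en-1-yl)-2-phenyl-3,4-dihydro-2H-chromen-7(8H)-one
Conditions: NaBH4, CeCl3·7H2O, MeOH, −78 °C; aq NaHCO3 quench
Reagents that add atoms: none
Why: Luche 1,2-reduction should pick C4=O over C7=O (the latter is flanked by the quaternary C8 and deactivated by both O1 and the methoxy group), and axial hydride delivery to the half-chair with the C2 phenyl group equatorial should give the equatorial alcohol, that is the 2,4-cis (4S) isomer as in flavanone reductions.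

**Compound list**
1 | methyl acetoacetate | COC(=O)CC(C)=O | starting material
2 | prenyl bromide | CC(C)=CCBr | starting material
3 | methyl 2-acetyl-5-methyl-2-(3-methylbut-2-en-1-yl)hex-4-enoate | COC(=O)C(CC=C(C)C)(CC=C(C)C)C(C)=O | intermediate
4 | enol phosphate of 3 (diethyl 1-substituted vinyl phosphate) | COC(=O)C(CC=C(C)C)(CC=C(C)C)C(=C)OP(=O)(OCC)OCC | intermediate
5 | methyl 2-ethynyl-5-methyl-2-(3-methylbut-2-en-1-yl)hex-4-enoate | COC(=O)C(CC=C(C)C)(CC=C(C)C)C#C | intermediate
6 | 2-ethynyl-5-methyl-2-(3-methylbut-2-en-1-yl)hex-4-enoic acid | OC(=O)C(CC=C(C)C)(CC=C(C)C)C#C | intermediate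
7 | 1,1-dimethoxyethene | C=C(OC)OC | starting material
8 | 2-ethynyl-5-methyl-2-(3-methylbut-2-en-1-yl)hex-4-enoyl chloride | ClC(=O)C(CC=C(C)C)(CC=C(C)C)C#C | intermediate
9 | 4-ethynyl-1,1-dimethoxy-7-methyl-4-(3-methylbut-2-en-1-yl)octa-1,6-dien-3-one | COC(OC)=CC(=O)C(CC=C(C)C)(CC=C(C)C)C#C | intermediate
10 | (S)-3-hydroxy-3-phenylpropanoic acid | OC(=O)C[C@H](O)c1ccccc1 | starting material
11 | benzenesulfonic (S)-3-hydroxy-3-phenylpropanoic anhydride | O=S(=O)(OC(=O)C[C@H](O)c1ccccc1)c1ccccc1 | intermediate
12 | (S)-4-phenyloxetan-2-one | O=C1C[C@@H](c2ccccc2)O1 | intermediate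
13 | lithium acetylide of 9 | [Li]C#CC(CC=C(C)C)(CC=C(C)C)C(=O)C=C(OC)OC | intermediate
14 | (9S)-9-hydroxy-1,1-dimethoxy-4,4-bis(3-methylbut-2-en-1-yl)-9-phenylnon-1-en-5-yne-3,7-dione | COC(OC)=CC(=O)C(CC=C(C)C)(CC=C(C)C)C#CC(=O)C[C@H](O)c1ccccc1 | intermediate
15 | (2S)-6-[1,1-dimethoxy-7-methyl-4-(3-methylbut-2-en-1-yl)-3-oxoocta-1,6-dien-4-yl]-2-phenyl-2,3-dihydro-4H-pyran-4-one | COC(OC)=CC(=O)C(CC=C(C)C)(CC=C(C)C)C1=CC(=O)C[C@@H](c2ccccc2)O1 | intermediate
16 | (2S)-5-methoxy-8,8-bis(3-methylbut-2-en-1-yl)-2-phenyl-2,3-dihydro-4H-chromene-4,7(8H)-dione | COC1=CC(=O)C(CC=C(C)C)(CC=C(C)C)C2=C1C(=O)C[C@@H](c1ccccc1)O2 | intermediate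
17 | pongaflavanol, (2S,4S) | COC1=CC(=O)C(CC=C(C)C)(CC=C(C)C)C2=C1[C@@H](O)C[C@@H](c1ccccc1)O2 | target

**Step count**
Total step count: 7. Longest linear sequence: 6 (steps 1, 2, 3, 4, 6, 7).

**Steps most likely to fail**

Step 6.
- What may go wrong: enolisation or alkyl–oxygen opening of the lactone, a second addition of the acetylide to the freshly formed ynone, retro-aldol or elimination of the lithium aldolate with loss of configuration at C2, or a sluggish acid-phase closure of ring A.
- Fallback: it sets out from 12 and 9 and returns at 14. Lactone 12 is opened with MeNH(OMe)·HCl and i-PrMgCl to (S)-3-hydroxy-N-methoxy-N-methyl-3-phenylpropanamide F1. Silylation with Et3SiCl and imidazole gives the triethylsilyl ether F2. Acetylide 13 is added to F2, where the chelated tetrahedral intermediate stops double addition, and this gives the silyl-protected ynone F3. HF·pyridine frees 14, which is then closed to 15 and 16 with camphor-10-sulfonic acid as a separate operation.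

Step 4.
- What may go wrong: slow acylation by the hindered acid chloride, or chloride-induced demethylation of the dialkoxycarbenium intermediate to the beta-keto ester.
- Fallback: it sets out from 6 and returns at 9. Acid 6 is converted through 8 with MeNH(OMe)·HCl and Et3N into 2-ethynyl-N-methoxy-N,5-dimethyl-2-(3-methylbut-2-en-1-yl)hex-4-enamide F4. Excess LiC≡COMe, made from ClCH2CH(OMe)2 and LiNEt2, adds to F4 to give the methoxyethynyl ketone F5. Base-catalysed conjugate addition of methanol to the alkoxy ynone then gives 9.

Step 7.
- What may go wrong: hydride attack at C7 or conjugate reduction, poor facial selectivity, or methanolysis of the easily ionised C4 alcohol in the Lewis acidic medium.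
- Fallback: it sets out from 16 and returns at 17, and it makes no new compound (entry F0). It is a catalyst-controlled asymmetric transfer hydrogenation with RuCl[(S,S)-TsDPEN](p-cymene) and HCO2H/Et3N in CH2Cl2. The catalyst sets (4S) and cannot reach the hindered C7 carbonyl. The amine lets 16 epimerise at C2 by reversible oxa-Michael opening, so any erosion at C2 should be funnelled into the faster-reduced (2S) isomer (dynamic kinetic resolution).

**Further compounds**
F1 | step 6 | (S)-3-hydroxy-N-methoxy-N-methyl-3-phenylpropanamide | CON(C)C(=O)C[C@H](O)c1ccccc1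
F2 | step 6 | (S)-N-methoxy-N-methyl-3-phenyl-3-(triethylsilyloxy)propanamide | CON(C)C(=O)C[C@H](O[Si](CC)(CC)CC)c1ccccc1
F3 | step 6 | triethylsilyl ether of 14 | COC(OC)=CC(=O)C(CC=C(C)C)(CC=C(C)C)C#CC(=O)C[C@H](O[Si](CC)(CC)CC)c1ccccc1
F4 | step 4 | 2-ethynyl-N-methoxy-N,5-dimethyl-2-(3-methylbut-2-en-1-yl)hex-4-enamide | CON(C)C(=O)C(CC=C(C)C)(CC=C(C)C)C#C
F5 | step 4 | 4-ethynyl-1-methoxy-7-methyl-4-(3-methylbut-2-en-1-yl)oct-6-en-1-yn-3-one | COC#CC(=O)C(CC=C(C)C)(CC=C(C)C)C#C
F0 | step 7 | none | none
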